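## Analysis of the target

The target is a C20 gibberellin triacid, numbered in the gibberellane way: ring A is C1–C5 and C10, ring B is C5, C6, C8, C9 and C10, ring C is C8, C9 and C11–C14, and ring D is C8, C14, C13, C16 and C15, so that rings C and D together form a bicyclo[3.2.1]octane. It carries three carboxylic acids (C7 on C6, C19 on C4, C20 on C10), the C18 methyl group on C4 and a 15-hydroxy-16-methylene allylic alcohol. There are eight stereocentres (C4, C5, C6, C8, C9, C10, C13, C15), three of them quaternary (C4, C8, C10), and C8 and C10 flank C9. Rings A and B are trans-fused (C20 α, 5-H β), C19 and C20 stand 1,3-diaxial on the α face of ring A, C7 is β and trans to the C5–C4 bond, rings B and C are cis-fused, the C15–C16 bridge lies on the β face, and the 15-hydroxyl points towards C9 and C11. The sensitive points are the allylic alcohol next to the exocyclic alkene (acid-labile and prone to skeletal rearrangement), the epimerisable C6–H, and the C19/C20 pair, which closes to a δ-lactone whenever C20 is a free carbinol beside an unhindered C19 ester. The synthesis is hard because of the congested C8–C9–C10 array and because four carboxyl-level carbons (C7, C15, C19, C20) must be told apart. The strategy rests on one feature: on ring B the bonds C10–C20, C9–C11 and C8–C14 all lie on the α face, so an oxygen on C20 can hold a diene over C8=C9 and deliver C11 to C9 and C14 to C8.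

## Retrosynthetic reasoning

**End game (39 back to 34).** The acids are unmasked last. The C7 methyl ester of 38 is cut at the O–methyl bond, so no acid touches the allylic alcohol. The 15-hydroxyl of 38 comes from 1,2-reduction of enone 37. The C19 tert-butyl ester (36) and the C20 carbinol (35, 34) are taken back while the enone is still present. C20 stays at the alcohol level until then because it is the anchor of the tether.

**C17 (34 back to 30).** The exocyclic methylene is cut from ketone 32 (through 33), whose only enolisable position is C16. Ketone 32 comes from sulfone 31 by C–S cleavage, and 31 from 30 by saturation of C11=C12. That saturation must precede the methylenation.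

**Ring D, bond C13–C16 (30 back to 27).** Cutting C13–C16 gives allylic carbonate 29, in which the C15 β-keto sulfone is the soft C16 nucleophile. Palladium allylic alkylation proceeds with net retention, so the C11 oxygen must sit on the face of ring C that carries C15. Carbonate 29 comes from diol 27 through the C20 silyl ether 28.

**C11–O from C11–Si (27 back to 26).** The allylic oxygen is a carbon–silicon bond in disguise. Oxidation with retention turns siloxane 26 into 27 and sets C20 free at the same time.

**Ring C, bonds C9–C11 and C8–C14 (26 back to 25).** This is the key disconnection. Both bonds are cut at once to give the AB cyclopentenyl ketone 25, in which an (E)-butadienylsilyl group hangs from the C20 oxygen. Cutting here removes ring C, the two ring-fusion stereocentres (C8, C9) and the C11 stereocentre in one step, with face and regiochemistry fixed by the tether. The C8 acyl group is chosen as the β-keto sulfone itself: a C8 ester could not later be distinguished from the C7 and C19 esters, whereas the keto sulfone activates the dienophile and is the ring D nucleophile.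

**Si–O (25 back to 20 and 24).** The tether is cut to AB alcohol 20 and chlorosilane 24. Chlorosilane 24 comes from 21 and 22 (through 23) by silylation and loss of SO2.

**C6 configuration and C18 (20 back to 17).** Alcohol 20 is the methanolysis product of bridged lactone 18. The lactone ties C7 to C20 on the α face, so C6 must be epimerised after opening, through 19. The lactone pays for itself one step earlier: in 18 ring A is locked with C20 axial and C6 is a bridgehead, so the C19 ester enolate of 17 is the only one that can form, and it is methylated from the β face.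

**C15–C16 (17 back to 14).** The keto sulfone 17 is cut between C15 and C16 to acid 15 (activated as 16) and a sulfonyl-stabilised carbanion. Acid 15 is the oxidation product of enal 14. The bond is made at the acyl level because a C15 alkoxide would lie next to the C7 lactone carbonyl.

**Ring B, bond C8=C9 (14 back to 12).** The enal is cut by retro-aldol condensation to dialdehyde 13, the ozonolysis product of diene 12. Only C8 can act as the nucleophile, and only a five-membered ring can form.

**C6–C8 and C5–C6 (12 back to 8).** The allyl group of 12 (C8, C15) is cut from lactone 11. The C5–C6 bond of 11 (through acetal 10) is cut to a radical tethered to the C20 oxygen in 9, which comes from 8. The tether can reach C5 only on the face of C20, which places C6 cis to C20 and trans to the C9 precursor. This is the trans A/B relationship, set before ring B exists.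

**C19 and the C10 quaternary centre (8 back to 1).** Ester 7 comes from enol triflate 6 by carbonylation. Triflate 6 is the trapped enolate 5 of a catalytic asymmetric conjugate addition of an (E)-alkenyl group (the C9 precursor) to enone 4. This is the only step that needs external asymmetric induction. Enone 4 comes from 3 and, by dearomatisation through 2, from 1.

## Alternatives that were turned down

**Alternative 1: one cycloaddition for rings A and B.** The bonds C5–C10 and C3–C4 are cut. In the forward sense a Lewis acid would drive a C10=C1–C2=C3 diene attached to C9 onto a C4=C5 enoate carried by the C8 side chain, giving A1.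
- For it: two rings and the C4/C5/C10 triad arise in one late step on a finished C/D bicycle. On rings and stereocentres per step it is stronger than the chosen plan.
- Against it: the diene terminus C10 is fully substituted and the dienophile is trisubstituted, so two quaternary centres (C4 and C10) must form in one crowded transition state. Face and endo/exo control rest on remote centres, with no tether on the reacting face.
- After the step: A1 still needs C1=C2 saturated, C18 deoxygenated, two carbinols raised to acids and C17 added.
- Comparison: the chosen route builds only one ring in its key step, but every selectivity of that step is enforced by a covalent tether, and the ring A triad is made by three separately controllable reactions.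

**Alternative 2: lactone-tethered Michael addition.** The bond C4–C5 is cut. The γ-deprotonated tiglate ester of the C20 carbinol would add through its α-carbon to C5 of a ring B enoate, giving the 19,20-lactone A2.
- For it: it uses the same C20 oxygen as the chosen plan and turns the C19/C20 lactone from a liability into the controlling element. For the C4–C5–C10 triad it is at least as convincing as the present sequence.
- Against it: ring A is still open in A2 and needs ring closure and hydrogenation. α- versus γ-attack of the dienolate on a β-carbon next to quaternary C10 is uncertain. Above all, C20 ends inside a δ-lactone, while the target needs C19 and C20 both as free acids. Opening that lactone and oxidising C20 beside a free C19 carboxylate, late and in the presence of the allylic alcohol, is the weak point.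
- Comparison: the chosen route spends more steps on the triad, but it keeps C19 as a hindered tert-butyl ester that cannot lactonise and oxidises C20 directly.

**Alternative 3: interrupted Nazarov cascade.** The bonds C9–C10 and C8–C15 are cut. Acid would close the C10=C5–C6(=O)–C8=C9 dienone in a conrotatory sense, and the oxyallyl cation would be caught at C8 by an allylsilane on C13, giving A3.
- For it: it is the most convergent of the four. Rings B and D and the C8 and C10 quaternary centres form in one operation, and the 16-methylene arrives with them.
- Against it: torquoselectivity must be imposed on a fully substituted dienone, and the cation can be trapped at C5 as well as at C8. In A3, C6 is a ketone that must be homologated to a stereodefined C6–CO2H. The 15-oxygen is missing; allylic oxidation would approach from the exo face and so should give the C15 epimer of the target.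
- Comparison: the chosen route is longer before its key step, but it carries C7 and C15 at the right oxidation level from ring B onward and leaves no stereocentre to be reset.

Key step: step 17

Remarks on the chemistry (assumptions):
- Faces: α is the face of ring B that carries C20 and β is the opposite face. In intermediates before ring B exists, the same labels are used for the carbons that become C4, C5, C6 and C10.
- The 15-hydroxyl of the target is endo in the bicyclo[3.2.1]octane: it lies on the side of C9 and C11 and is trans to C6 on ring D.
- The sense of induction of the phosphinamine ligand in step 3 is set by the choice of its enantiomer. The (S,S)-ligand is written for definiteness, and its antipode is used if the sense is reversed.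

## Route

Step 1
Reactants: 1 3-methoxybenzyl alcohol
Product: 3 3-(hydroxymethyl)cyclohex-2-en-1-one, via dienol ether 2 (not isolated)
Conditions: Li, NH3 (l), t-BuOH, THF, −78 to −33 °C; then 2 M HCl, THF, rt
Reagents that add atoms: water, O
Why: Birch reduction of the anisole ring (the benzylic alkoxide resists C–O cleavage) gives the 1,4-dihydro enol ether 2; acid hydrolysis and migration of the double bond into conjugation give the β-substituted enone.

Step 2
Reactants: 3 3-(hydroxymethyl)cyclohex-2-en-1-one
Product: 4 3-{[tert-butyl(dimethyl)silyl]oxymethyl}cyclohex-2-en-1-one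
Conditions: t-BuMe2SiCl, imidazole, DMF, 0 °C to rt
Reagents that add atoms: tert-butyl(chloro)dimethylsilane, CC(C)(C)[Si](C)(C)Cl
Why: Standard silylation; the future C20 oxygen must be inert to the organoaluminium reagent of step 3.

Step 3
Reactants: 4 3-{[tert-butyl(dimethyl)silyl]oxymethyl}cyclohex-2-en-1-one
Product: 6 (R)-3-[(E)-hex-1-enyl]-3-{[tert-butyl(dimethyl)silyl]oxymethyl}cyclohex-1-en-1-yl trifluoromethanesulfonate, via aluminium enolate 5 (not isolated)
Conditions: hex-1-yne, i-Bu2AlH, hexane, 50 °C; then 4, copper thiophene-2-carboxylate Cu(O2CC4H3S) (5 mol %), (S,S)-Ph2PN[CH(Me)Ph]2 (10 mol %), Et2O, −30 °C; MeLi, THF, −78 °C; PhNTf2, −78 to 0 °C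
Reagents that add atoms: (E)-hex-1-enyl(diisobutyl)aluminium, CCCC/C=C/[Al](CC(C)C)CC(C)C; N-phenylbis(trifluoromethanesulfonimide), O=S(=O)(N(c1ccccc1)S(=O)(=O)C(F)(F)F)C(F)(F)F
Why: Copper-catalysed asymmetric conjugate addition of an alkenylalane to a β-substituted cyclohexenone creates the C10 quaternary centre, the chiral phosphinamine choosing the enone face; the regiodefined enolate 5 is turned into its ate complex and O-sulfonylated, which fixes the C4=C5 double bond on the hindered side of the ketone.

Step 4
Reactants: 6 enol triflate
Product: 7 tert-butyl (R)-3-[(E)-hex-1-enyl]-3-{[tert-butyl(dimethyl)silyl]oxymethyl}cyclohex-1-ene-1-carboxylate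
Conditions: Pd(OAc)2 (5 mol %), dppf, CO (1 atm), t-BuOH/DMF, Et3N, 70 °C
Reagents that add atoms: carbon monoxide, [C-]#[O+]; tert-butanol, CC(C)(C)O
Why: Palladium-catalysed alkoxycarbonylation of the enol triflate installs C19 on C4; the tert-butyl ester is chosen because the C20 oxygen cannot acylate itself on it later and because it is removed without a nucleophile.

Step 5
Reactants: 7 silyl ether
Product: 8 tert-butyl (R)-3-[(E)-hex-1-enyl]-3-(hydroxymethyl)cyclohex-1-ene-1-carboxylate
Conditions: Bu4NF, AcOH, THF, 0 °C to rt
Reagents that add atoms: none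
Why: Buffered fluoride desilylation frees the C20 hydroxyl without transesterification onto the enoate.

Step 6
Reactants: 8 homoallylic alcohol
Product: 9 tert-butyl (R)-3-[(2-bromo-1-ethoxyethoxy)methyl]-3-[(E)-hex-1-enyl]cyclohex-1-ene-1-carboxylate (acetal carbon as a mixture)
Conditions: N-bromosuccinimide, ethyl vinyl ether, CH2Cl2, −40 °C to rt
Reagents that add atoms: N-bromosuccinimide, O=C1CCC(=O)N1Br; ethyl vinyl ether, C=COCC
Why: Bromoetherification of the electron-rich vinyl ether by the alcohol gives the mixed bromoacetal; the enoate and the hexenyl alkene are far less nucleophilic and are left alone.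

Step 7
Reactants: 9 bromoacetal
Product: 10 cis-fused bicyclic ethyl acetal (ring A fused to the C10–C20–O–C7–C6–C5 ring; C6 and C20 cis on ring A, 5-H β, hexenyl on C10 trans to C6; C4 and C7 as epimer mixtures)
Conditions: Bu3SnH (slow addition), AIBN (cat.), benzene, 80 °C
Reagents that add atoms: none
Why: Ueno–Stork haloacetal radical cyclisation: the nucleophilic primary radical adds 6-exo to C5 of the electron-poor enoate, which is polarity-matched and so preferred over the unactivated hexenyl alkene. The four-atom tether from C20 reaches C5 only on the face of C20, so C6 ends cis to C20 and trans to the future C9, the trans A/B relationship; the α-ester radical at C4 is then reduced by the stannane.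

Step 8
Reactants: 10 bicyclic acetal
Product: 11 cis-fused δ-lactone (C7(=O)–O–C20; C4 epimer mixture)
Conditions: CrO3, H2SO4, acetone/H2O, 0 °C
Reagents that add atoms: water, O
Why: Jones oxidation hydrolyses the mixed acetal to the lactol and oxidises it to the lactone; the alkene and the tert-butyl ester tolerate the short cold exposure.

Step 9
Reactants: 11 δ-lactone
Product: 12 6-allyl δ-lactone (allyl on the face of the lactone ring that carries the hexenyl group; C4 epimer mixture)
Conditions: LiN(SiMe3)2, THF, −78 °C; allyl bromide, −78 to −30 °C
Reagents that add atoms: allyl bromide, C=CCBr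
Why: The amide base enolises only the δ-lactone, which is several pK units more acidic than the hindered tert-butyl ester C–H; allyl bromide should enter anti to the C5–C4 bond, that is syn to the hexenyl group, and the other C6 epimer can be equilibrated through the lactone enolate.

Step 10
Reactants: 12 6-allyl δ-lactone
Product: 14 bridged enal lactone (trans-fused AB hydrindene, C8=C9, formyl on C8, 7,20-lactone bridging C6 and C10 on the α face; C4 epimer mixture), via dialdehyde lactone 13 (not isolated)
Conditions: O3, CH2Cl2, −78 °C; PPh3; concentrate; then Bn2NH·CF3CO2H (20 mol %), benzene, rt to 50 °C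
Reagents that add atoms: ozone, [O-][O+]=O
Why: Ozonolysis turns the hexenyl group into the C9 aldehyde and the allyl group into the C15 aldehyde; the enamine of the only enolisable aldehyde attacks the non-enolisable C9 aldehyde (5-enolexo aldol) and dehydration gives the C8=C9 enal, the lactone holding C8 and C9 on the same face.

Step 11
Reactants: 14 bridged enal lactone
Product: 15 bridged enoic acid lactone (C8–CO2H on the frame of 14; C4 epimer mixture)
Conditions: NaClO2, NaH2PO4, 2-methylbut-2-ene, t-BuOH/H2O, 0 °C to rt
Reagents that add atoms: sodium chlorite, [Na+].[O-]Cl=O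
Why: Pinnick oxidation: chlorous acid adds to the aldehyde and fragments to the acid, and 2-methylbut-2-ene removes the HOCl formed, so the C8=C9 alkene, the lactone and the tert-butyl ester are left alone. C15 is taken to the acyl level before C16 is attached because a C15 alkoxide would lie within reach of the C7 lactone carbonyl.

Step 12
Reactants: 15 bridged enoic acid lactone
Product: 17 enone β-keto sulfone lactone (C8=C9, C8–C(=O)CH2SO2Ph; C4 epimer mixture), via acyl imidazolide 16 (not isolated)
Conditions: 1,1'-carbonyldiimidazole, THF, rt; then PhSO2CH2Li (2.1 equiv, from PhSO2CH3 and n-BuLi), THF, −78 °C; aq. NH4Cl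
Reagents that add atoms: methyl phenyl sulfone, CS(=O)(=O)c1ccccc1
Why: Acylation of a sulfonyl-stabilised carbanion: the acyl imidazolide is far more electrophilic than the lactone or the tert-butyl ester, and the β-keto sulfone is deprotonated by the second equivalent as it forms, which protects it from further attack. The keto sulfone is both the acyl group that activates C8=C9 as a dienophile and the later soft nucleophile for ring D.

Step 13
Reactants: 17 enone β-keto sulfone lactone
Product: 18 4β-methyl-4α-(tert-butoxycarbonyl) enone β-keto sulfone lactone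
Conditions: LiN(i-Pr)2 (2.2 equiv), THF, −78 to −40 °C; MeI (1.1 equiv), −78 to −40 °C
Reagents that add atoms: iodomethane, CI
Why: The first equivalent of base deprotonates the β-keto sulfone and thereby protects the enone, the second forms the exocyclic C19 ester enolate at C4 (C6 is a bridgehead and cannot enolise); in the locked trans-fused frame C20 is axial on the α face, so iodomethane enters equatorially from the β face, the classical outcome of exocyclic ester-enolate alkylation beside an axial angular substituent.

Step 14
Reactants: 18 methylated lactone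
Product: 20 AB alcohol (methyl 6β-carboxylate, C20–OH, tert-butyl 19-oate, C8=C9 enone with C8–C(=O)CH2SO2Ph), via 6-epi hydroxy ester 19 (not isolated)
Conditions: NaOMe (2.2 equiv), MeOH, 0 °C to rt; AcOH quench at 0 °C
Reagents that add atoms: methanol, CO
Why: Methoxide opens the bridged lactone by transesterification to 19; its C6 then epimerises through the ester enolate to the C7-β configuration, trans to the C4 substituent on C5, which can no longer lactonise onto C20, while the hindered tert-butyl ester at C19 is not attacked by the C20 alkoxide.

Step 15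
Reactants: 21 3-sulfolene; 22 dichlorodimethylsilane
Product: 24 [(E)-buta-1,3-dien-1-yl](chloro)dimethylsilane, via silylsulfolene 23 (not isolated)
Conditions: 22 (3 equiv), LiN(SiMe3)2, THF, −78 °C; filter and strip under N2; toluene, 110 °C; distil
Reagents that add atoms: none
Why: The sulfolene α-anion is silylated as it forms; cheletropic loss of SO2 is disrotatory and places the 2-substituent of the sulfolene on the outside of the diene, giving the (E)-1-silyldiene.

Step 16
Reactants: 20 AB alcohol; 24 dienylchlorosilane
Product: 25 C20 O-[(E)-buta-1,3-dienyl](dimethyl)silyl ether of 20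
Conditions: imidazole, CH2Cl2, 0 °C to rt
Reagents that add atoms: none
Why: Silylation of the primary neopentyl alcohol with the chlorosilane; any silyl enol ether formed at the β-keto sulfone is hydrolysed on work-up.

Step 17
Reactants: 25 dienylsilyl ether
Product: 26 siloxane-bridged ABC tricycle (C12=C13; C11–Si on the face of ring C that carries C15; C8 bearing C(=O)CH2SO2Ph on the β face of ring B; 9-H β)
Conditions: toluene (0.01 M), 2,6-di-tert-butyl-4-methylphenol (cat.), 150 °C, sealed tube
Reagents that add atoms: none
Why: A concerted, normal-demand [4+2] cycloaddition between the 1-silylbutadiene and the acyl-activated C8=C9 alkene forms C9–C11 and C8–C14; the closest known reaction type is the temporary silicon-tethered intramolecular Diels–Alder reaction of dienylsilyl ethers, a decatriene-type cycloaddition. Ring C closes as the cyclohexene of the cycloaddition. The siloxane (C9, C10, C20, O, Si, C11) closes with it as the six-membered tether ring, cis-fused to ring B and trans-fused to ring C. C8 and C9 are set by the anchor: the tether starts at C20 on the α face, so the diene can add only to the α face, suprafacially, which puts C14 and C11 α and the acyl group and 9-H β. C11 is set by the transition-state geometry: with the (E)-diene only the acyl-endo, tether-exo arrangement lets the Si–O–C20 chain span from C11 to C10, and this places silicon trans to C10 and cis to C15 on ring C. The step needs facial, regiochemical and endo/exo selectivity; the first two are enforced by the length and anchoring of the tether (C11, not C14, must bond to C9), the third by the tether geometry, reinforced by the endo preference of the carbonyl. Thermal activation is used because Me2AlCl or Et2AlCl would be consumed by the acidic β-keto sulfone. The C7-β ester lies on the face opposite to the incoming diene and does not hinder it.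

Step 18
Reactants: 26 siloxane-bridged tricycle
Product: 27 11,20-diol (C11–OH on the face of ring C that carries C15)
Conditions: KF, KHCO3, 30% H2O2, THF/MeOH, rt to 40 °C
Reagents that add atoms: hydrogen peroxide, OO
Why: Tamao oxidation of the alkoxy(allyl)silane: hydroperoxide adds to the fluoride-activated silicon and C11 migrates to oxygen with retention, so the allylic hydroxyl keeps the face of C15 and C20–OH is set free; the β-keto sulfone sits as its enolate and the neopentyl C15 ketone is too hindered for peroxide attack.

Step 19
Reactants: 27 11,20-diol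
Product: 28 20-O-tert-butyldimethylsilyl ether
Conditions: t-BuMe2SiCl (1.1 equiv), imidazole, CH2Cl2, 0 °C
Reagents that add atoms: tert-butyl(chloro)dimethylsilane, CC(C)(C)[Si](C)(C)Cl
Why: The primary C20 hydroxyl is silylated in preference to the hindered secondary allylic C11 hydroxyl.

Step 20
Reactants: 28 20-silyl ether
Product: 29 11-methyl carbonate
Conditions: ClCO2Me, pyridine, DMAP (cat.), CH2Cl2, 0 °C to rt
Reagents that add atoms: methyl chloroformate, COC(=O)Cl
Why: Acylation of the remaining allylic alcohol gives a leaving group that generates its own base on ionisation.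

Step 21
Reactants: 29 allylic carbonate
Product: 30 tetracycle with ring D closed (C13–C16 bond, C11=C12, 16-phenylsulfonyl-15-ketone; C16 as a mixture)
Conditions: Pd(PPh3)4 (5 mol %), THF, 50 °C
Reagents that add atoms: none
Why: Tsuji–Trost allylic alkylation: zerovalent palladium ionises the carbonate with inversion, the methoxide released deprotonates the β-keto sulfone, and C16 attacks the allyl unit anti to palladium, on the face of C15, at the less hindered terminus C13 (5-exo closure, net retention); this sets C13 and leaves C11=C12.

Step 22
Reactants: 30 tetracyclic alkene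
Product: 31 11,12-dihydro tetracycle
Conditions: H2 (1 atm), Pd/C, EtOAc, rt
Reagents that add atoms: none
Why: Hydrogenation of the cis-disubstituted ring C alkene, done before the exocyclic enone is made.

Step 23
Reactants: 31 β-keto sulfone
Product: 32 15-ketone (C16 methylene group, 20-O-silyl ether)
Conditions: SmI2, THF/MeOH, −78 °C
Reagents that add atoms: none
Why: Reductive cleavage of the α-sulfonyl ketone by divalent samarium gives the samarium enolate, which is protonated; the esters and the hindered ketone are not reduced under these conditions.

Step 24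
Reactants: 32 15-ketone
Product: 34 16-methylene-15-ketone (20-O-silyl ether), via Mannich base 33 (not isolated)
Conditions: LiN(SiMe3)2, THF, −78 °C; [Me2N=CH2]I, −78 °C to rt; then MeI, CH2Cl2, rt; aq. NaHCO3
Reagents that add atoms: dimethyl(methylidene)ammonium iodide, C=[N+](C)C.[I-]
Why: C16 is the only enolisable position of the ketone (C8 is quaternary), and the weak amide base leaves the C6 ester proton alone; Mannich reaction, quaternisation and elimination give the α-methylene ketone.

Step 25
Reactants: 34 silyl ether enone
Product: 35 20-alcohol enone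
Conditions: HF·pyridine, pyridine, THF, 0 °C to rt
Reagents that add atoms: none
Why: Buffered fluoride removes the silyl group without a nucleophile that could add to the exocyclic enone.

Step 26
Reactants: 35 20-alcohol enone
Product: 36 20-oic acid (7-methyl ester, 19-tert-butyl ester, 16-methylene-15-ketone)
Conditions: CrO3, H2SO4, acetone/H2O, 0 °C
Reagents that add atoms: water, O
Why: Jones oxidation takes the neopentyl primary alcohol through the aldehyde hydrate to the acid; the enone is inert, and no free C19 acid is present to trap C20 as a lactone.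

Step 27
Reactants: 36 20-oic acid
Product: 37 19,20-dioic acid 7-methyl ester enone
Conditions: CF3CO2H, CH2Cl2, 0 °C
Reagents that add atoms: none
Why: Acidolysis of the tert-butyl ester by loss of isobutene, carried out before the acid-sensitive allylic alcohol exists.

Step 28
Reactants: 37 enone diacid
Product: 38 15-hydroxy-16-methylene 19,20-dioic acid 7-methyl ester (15-OH towards C9 and C11)
Conditions: NaBH4 (excess), CeCl3·7H2O, MeOH, −78 to −20 °C
Reagents that add atoms: none
Why: Luche 1,2-reduction; hydride should approach C15 from the exo face (the C14 side), because the endo face is shielded by the axial hydrogen on C11 and by 9-H. This places the hydroxyl on the endo side as in the target, trans to C6 and out of reach of the C7 ester.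

Step 29
Reactants: 38 7-methyl ester
Product: 39 target gibberellin triacid
Conditions: n-PrSLi (excess, from n-PrSH and n-BuLi), HMPA, rt to 50 °C; cold 1 M HCl work-up
Reagents that add atoms: none
Why: The thiolate cleaves the hindered methyl ester by SN2 attack at the methyl carbon, so neither strong acid nor hot hydroxide touches the allylic alcohol, the exocyclic alkene or C6.

## Compound list

1 | 3-methoxybenzyl alcohol | COc1cccc(CO)c1 | starting material
2 | (5-methoxycyclohexa-1,4-dien-1-yl)methanol | COC1=CCC=C(CO)C1 | intermediate (not isolated)
3 | 3-(hydroxymethyl)cyclohex-2-en-1-one | O=C1C=C(CO)CCC1 | intermediate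
4 | 3-{[tert-butyl(dimethyl)silyl]oxymethyl}cyclohex-2-en-1-one | O=C1C=C(CO[Si](C)(C)C(C)(C)C)CCC1 | intermediate
5 | diisobutylaluminium (R)-3-[(E)-hex-1-enyl]-3-{[tert-butyl(dimethyl)silyl]oxymethyl}cyclohex-1-en-1-olate | CCCC/C=C/[C@]1(CO[Si](C)(C)C(C)(C)C)CCCC(O[Al](CC(C)C)CC(C)C)=C1 | intermediate (not isolated)
6 | (R)-3-[(E)-hex-1-enyl]-3-{[tert-butyl(dimethyl)silyl]oxymethyl}cyclohex-1-en-1-yl trifluoromethanesulfonate | CCCC/C=C/[C@]1(CO[Si](C)(C)C(C)(C)C)CCCC(OS(=O)(=O)C(F)(F)F)=C1 | intermediate
7 | tert-butyl (R)-3-[(E)-hex-1-enyl]-3-{[tert-butyl(dimethyl)silyl]oxymethyl}cyclohex-1-ene-1-carboxylate | CCCC/C=C/[C@]1(CO[Si](C)(C)C(C)(C)C)CCCC(C(=O)OC(C)(C)C)=C1 | intermediate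
8 | tert-butyl (R)-3-[(E)-hex-1-enyl]-3-(hydroxymethyl)cyclohex-1-ene-1-carboxylate | CCCC/C=C/[C@]1(CO)CCCC(C(=O)OC(C)(C)C)=C1 | intermediate
9 | tert-butyl (R)-3-[(2-bromo-1-ethoxyethoxy)methyl]-3-[(E)-hex-1-enyl]cyclohex-1-ene-1-carboxylate (acetal epimers) | CCCC/C=C/[C@]1(COC(CBr)OCC)CCCC(C(=O)OC(C)(C)C)=C1 | intermediate
10 | cis-fused bicyclic ethyl acetal: ring A with the C10–C20–O–C7(OEt)–C6–C5 ring, tert-butyl ester on C4, (E)-hex-1-enyl on C10, C6 cis to C20, 5-H β (C4 and C7 epimers) | CCCC/C=C/[C@]12CCCC(C(=O)OC(C)(C)C)[C@H]1CC(OCC)OC2 | intermediate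
11 | cis-fused δ-lactone (C7(=O)–O–C20), otherwise as 10 (C4 epimers) | CCCC/C=C/[C@]12CCCC(C(=O)OC(C)(C)C)[C@H]1CC(=O)OC2 | intermediate
12 | 6-allyl δ-lactone, allyl syn to the C10 hexenyl group (C4 epimers) | CCCC/C=C/[C@]12CCCC(C(=O)OC(C)(C)C)[C@H]1[C@H](CC=C)C(=O)OC2 | intermediate
13 | dialdehyde lactone (formyl on C10 as C9; 2-oxoethyl on C6 as C8–C15) | O=C[C@]12CCCC(C(=O)OC(C)(C)C)[C@H]1[C@H](CC=O)C(=O)OC2 | intermediate (not isolated)
14 | bridged enal lactone: trans-fused AB hydrindene, C8=C9, C8–CHO, 7,20-lactone on the α face, tert-butyl ester on C4 (C4 epimers) | O=CC1=C[C@]23CCCC(C(=O)OC(C)(C)C)[C@H]2[C@H]1C(=O)OC3 | intermediate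
15 | bridged enoic acid lactone: C8–CO2H on the frame of 14 (C4 epimers) | O=C(O)C1=C[C@]23CCCC(C(=O)OC(C)(C)C)[C@H]2[C@H]1C(=O)OC3 | intermediate
16 | acyl imidazolide of 15: C8–C(=O)(imidazol-1-yl) (C4 epimers) | O=C(n1ccnc1)C1=C[C@]23CCCC(C(=O)OC(C)(C)C)[C@H]2[C@H]1C(=O)OC3 | intermediate (not isolated)
17 | enone β-keto sulfone lactone: C8–C(=O)CH2SO2Ph on the frame of 14 (C4 epimers) | O=C(CS(=O)(=O)c1ccccc1)C1=C[C@]23CCCC(C(=O)OC(C)(C)C)[C@H]2[C@H]1C(=O)OC3 | intermediate
18 | 4β-methyl-4α-(tert-butoxycarbonyl) enone β-keto sulfone lactone | O=C(CS(=O)(=O)c1ccccc1)C1=C[C@]23CCC[C@@](C)(C(=O)OC(C)(C)C)[C@H]2[C@H]1C(=O)OC3 | intermediate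
19 | 6-epi hydroxy ester: C7 methyl ester α, C20–OH, otherwise as 20 | O=C(CS(=O)(=O)c1ccccc1)C1=C[C@]2(CO)CCC[C@@](C)(C(=O)OC(C)(C)C)[C@H]2[C@H]1C(=O)OC | intermediate (not isolated)
20 | AB alcohol: trans-fused hydrindene, 4β-methyl, tert-butyl 19-oate (α), 5β-H, methyl 6β-carboxylate, C8=C9 with C8–C(=O)CH2SO2Ph, C10 hydroxymethyl (α) | O=C(CS(=O)(=O)c1ccccc1)C1=C[C@]2(CO)CCC[C@@](C)(C(=O)OC(C)(C)C)[C@H]2[C@@H]1C(=O)OC | intermediate
21 | 3-sulfolene (2,5-dihydrothiophene 1,1-dioxide) | O=S1(=O)CC=CC1 | starting material
22 | dichlorodimethylsilane | C[Si](C)(Cl)Cl | starting material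
23 | 2-[chloro(dimethyl)silyl]-2,5-dihydrothiophene 1,1-dioxide | O=S1(=O)CC=CC1[Si](C)(C)Cl | intermediate (not isolated)
24 | [(E)-buta-1,3-dien-1-yl](chloro)dimethylsilane | C=C/C=C/[Si](C)(C)Cl | intermediate
25 | C20 O-[(E)-buta-1,3-dienyl](dimethyl)silyl ether of 20 | C=C/C=C/[Si](C)(C)OC[C@@]12CCC[C@@](C)(C(=O)OC(C)(C)C)[C@H]1[C@H](C(=O)OC)C(C(=O)CS(=O)(=O)c1ccccc1)=C2 | intermediate
26 | siloxane-bridged ABC tricycle: C12=C13, C11–SiMe2–O–C20, Si on the face of C15, C8–C(=O)CH2SO2Ph β, 9-H β | C1=C[C@H]2[C@H]3[C@]4(CO[Si]2(C)C)CCC[C@@](C)(C(=O)OC(C)(C)C)[C@H]4[C@H](C(=O)OC)[C@]3(C1)C(=O)CS(=O)(=O)c1ccccc1 | intermediate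
27 | 11,20-diol (C11–OH on the face of C15, C12=C13) | C1=C[C@H](O)[C@H]2[C@]3(CO)CCC[C@@](C)(C(=O)OC(C)(C)C)[C@H]3[C@H](C(=O)OC)[C@]2(C1)C(=O)CS(=O)(=O)c1ccccc1 | intermediate
28 | 20-O-tert-butyldimethylsilyl ether of 27 | C1=C[C@H](O)[C@H]2[C@]3(CO[Si](C)(C)C(C)(C)C)CCC[C@@](C)(C(=O)OC(C)(C)C)[C@H]3[C@H](C(=O)OC)[C@]2(C1)C(=O)CS(=O)(=O)c1ccccc1 | intermediate
29 | 11-methyl carbonate of 28 | C1=C[C@H](OC(=O)OC)[C@H]2[C@]3(CO[Si](C)(C)C(C)(C)C)CCC[C@@](C)(C(=O)OC(C)(C)C)[C@H]3[C@H](C(=O)OC)[C@]2(C1)C(=O)CS(=O)(=O)c1ccccc1 | intermediate
30 | tetracycle: ring D closed, C11=C12, 16-phenylsulfonyl-15-ketone (C16 epimers), 20-O-silyl ether | O=C1C(S(=O)(=O)c2ccccc2)[C@@H]2C=C[C@H]3[C@]4(CO[Si](C)(C)C(C)(C)C)CCC[C@@](C)(C(=O)OC(C)(C)C)[C@H]4[C@H](C(=O)OC)[C@]13C2 | intermediate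
31 | 11,12-dihydro derivative of 30 | O=C1C(S(=O)(=O)c2ccccc2)[C@@H]2CC[C@H]3[C@]4(CO[Si](C)(C)C(C)(C)C)CCC[C@@](C)(C(=O)OC(C)(C)C)[C@H]4[C@H](C(=O)OC)[C@]13C2 | intermediate
32 | 15-ketone with C16 methylene group (20-O-silyl ether, 7-methyl ester, 19-tert-butyl ester) | O=C1C[C@@H]2CC[C@H]3[C@]4(CO[Si](C)(C)C(C)(C)C)CCC[C@@](C)(C(=O)OC(C)(C)C)[C@H]4[C@H](C(=O)OC)[C@]13C2 | intermediate
33 | 16-(dimethylaminomethyl)-15-ketone (C16 epimers) | CN(C)CC1[C@@H]2CC[C@H]3[C@]4(CO[Si](C)(C)C(C)(C)C)CCC[C@@](C)(C(=O)OC(C)(C)C)[C@H]4[C@H](C(=O)OC)[C@]3(C2)C1=O | intermediate (not isolated)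
34 | 16-methylene-15-ketone, 20-O-silyl ether | C=C1[C@@H]2CC[C@H]3[C@]4(CO[Si](C)(C)C(C)(C)C)CCC[C@@](C)(C(=O)OC(C)(C)C)[C@H]4[C@H](C(=O)OC)[C@]3(C2)C1=O | intermediate
35 | 16-methylene-15-ketone, 20-alcohol | C=C1[C@@H]2CC[C@H]3[C@]4(CO)CCC[C@@](C)(C(=O)OC(C)(C)C)[C@H]4[C@H](C(=O)OC)[C@]3(C2)C1=O | intermediate
36 | 16-methylene-15-ketone, 20-oic acid, 7-methyl ester, 19-tert-butyl ester | C=C1[C@@H]2CC[C@H]3[C@]4(C(=O)O)CCC[C@@](C)(C(=O)OC(C)(C)C)[C@H]4[C@H](C(=O)OC)[C@]3(C2)C1=O | intermediate
37 | 16-methylene-15-ketone, 19,20-dioic acid, 7-methyl ester | C=C1[C@@H]2CC[C@H]3[C@]4(C(=O)O)CCC[C@@](C)(C(=O)O)[C@H]4[C@H](C(=O)OC)[C@]3(C2)C1=O | intermediate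
38 | 7-methyl ester of the target (15-hydroxy-16-methylene 19,20-dioic acid) | C=C1[C@@H]2CC[C@H]3[C@]4(C(=O)O)CCC[C@@](C)(C(=O)O)[C@H]4[C@H](C(=O)OC)[C@]3(C2)[C@@H]1O | intermediate
39 | target gibberellin: 15-hydroxy-16-methylene C20 gibberellin 7,19,20-triacid | C=C1[C@@H]2CC[C@H]3[C@]4(C(=O)O)CCC[C@@](C)(C(=O)O)[C@H]4[C@H](C(=O)O)[C@]3(C2)[C@@H]1O | target

## Step count and least certain steps

Total step count: 29. Longest linear sequence: 28 steps (steps 1–14 and 16–29); step 15 is the one-step side branch to the silane.

**Step 17 (key step).** The cycloaddition may be too slow at a temperature the substrate tolerates, because the dienophile is trisubstituted and flanked by two substituted carbons. The silyl group may also migrate to the enol oxygen of the acidic β-keto sulfone, which destroys the tether. At high temperature the tether-endo mode could compete and erode the C11 configuration.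
Fallback: take the sulfonyl group off for the cycloaddition, so that the dienophile is a plain methyl enone that tolerates a Lewis acid at low temperature, and put it back afterwards. It sets out from 20. SmI2 in THF/MeOH at −78 °C cleaves the C16–S bond and should give the methyl enone alcohol F1. Silylation with 24 gives the methyl enone dienylsilyl ether F2. Me2AlCl in CH2Cl2 at −78 to −20 °C should then give the tricyclic methyl ketone F3. LiN(SiMe3)2 (2.2 equiv) and PhSO2F sulfonylate C16, the only enolisable position of that ketone, which brings the route back at 26.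

**Step 3.** Enantioselectivity may be poor with the oxygenated β-substituent, isobutyl may transfer instead of hexenyl, or the aluminium enolate may be sulfonylated incompletely. Each loss would be carried through the whole route.
Fallback: resolve instead of inducing. It sets out from 4. The same alane with achiral CuBr·SMe2 and the same trapping gives the racemic enol triflate F4. Carbonylation gives the racemic tert-butyl ester F5 and desilylation the racemic alcohol F6. Esterification with (S)-O-methylmandelic acid (DCC, DMAP) and separation of the diastereomers gives the (S)-O-methylmandelate F7 of the (R)-alcohol. K2CO3/MeOH releases 8, where the route is rejoined.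

**Step 14.** Through the C6 enolate the C8=C9 double bond may migrate into conjugation with the C7 ester. Epimerisation of C6 may stay incomplete because the molecule already carries the negative charge of the keto sulfone. On long exposure the C20 alkoxide may attack C19.
Fallback: postpone the epimerisation until C8 is quaternary, at the price of a C7 ester on the reacting face during the cycloaddition. It sets out from 18. Brief methanolysis with K2CO3 at 0 °C and a cold acidic quench allows 19 to be isolated. Silylation with 24 gives the 6-epi dienylsilyl ether F8. Thermal cycloaddition as in step 17 gives the 6-epi tricycle F9. Tamao oxidation gives the 6-epi diol F10. NaOMe/MeOH then epimerises C6 with no possibility of alkene migration; any 7,20-lactone that re-forms is reopened under the same conditions, and the route is rejoined at 27.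

**Step 21.** C16 may attack the other allyl terminus, C11, which would also close a five-membered ring across C8 and C11. The enolate may be O-alkylated. Ionisation may be slow, because palladium has to approach ring C from the side of ring B.
Fallback: replace the allylic alkylation by a conjugate addition, which can only reach C13. It sets out from 28. Dess–Martin oxidation gives the C11 enone F11. K2CO3 or DBU induces intramolecular Michael addition of C16 to C13, giving the 11-oxo tetracycle F12. SmI2 in THF/MeOH at −78 °C removes the sulfonyl group and gives the 11,15-dione F13. Ethane-1,2-dithiol with Zn(OTf)2 converts the cyclohexanone carbonyl at C11 into its dithiolane F14, the neopentyl C15 ketone being too hindered. Acetone-deactivated Raney Ni then desulfurises it, and the route is rejoined at 32.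

**Step 28.** The C7 ester on C6 lies near the exo trajectory. Hydride may therefore be delivered from the endo face; the resulting alkoxide would point towards C7 and could acylate itself on the ester.
Fallback: turn C7 from an obstacle into the carrier of the hydride. It sets out from 37. Me3SnOH in 1,2-dichloroethane at 80 °C should cleave the C7 methyl ester without a free nucleophile that would stay on the exocyclic enone, giving the triacid enone F15. Me4NBH(OAc)3 in MeCN/AcOH at −20 °C is then bound by the C7 carboxyl group, which lies on the exo side of C15, and delivers hydride from that side. This is the carboxylic acid counterpart of the hydroxyl-directed triacetoxyborohydride reduction, and it arrives at 39 directly.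

## Further compounds

F1 | step 17 | methyl enone alcohol (C8–C(=O)CH3, C20–OH, methyl 6β-carboxylate) | CC(=O)C1=C[C@]2(CO)CCC[C@@](C)(C(=O)OC(C)(C)C)[C@H]2[C@@H]1C(=O)OC
F2 | step 17 | methyl enone dienylsilyl ether | C=C/C=C/[Si](C)(C)OC[C@@]12CCC[C@@](C)(C(=O)OC(C)(C)C)[C@H]1[C@H](C(=O)OC)C(C(C)=O)=C2
F3 | step 17 | siloxane-bridged tricyclic methyl ketone (C8–C(=O)CH3) | C1=C[C@H]2[C@H]3[C@]4(CO[Si]2(C)C)CCC[C@@](C)(C(=O)OC(C)(C)C)[C@H]4[C@H](C(=O)OC)[C@]3(C1)C(C)=O
F4 | step 3 | racemic enol triflate | CCCC/C=C/C1(CO[Si](C)(C)C(C)(C)C)CCCC(OS(=O)(=O)C(F)(F)F)=C1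
F5 | step 3 | racemic tert-butyl ester | CCCC/C=C/C1(CO[Si](C)(C)C(C)(C)C)CCCC(C(=O)OC(C)(C)C)=C1
F6 | step 3 | racemic alcohol | CCCC/C=C/C1(CO)CCCC(C(=O)OC(C)(C)C)=C1
F7 | step 3 | (S)-O-methylmandelate of 8 | CCCC/C=C/[C@]1(COC(=O)[C@@H](OC)c2ccccc2)CCCC(C(=O)OC(C)(C)C)=C1
F8 | step 14 | 6-epi dienylsilyl ether | C=C/C=C/[Si](C)(C)OC[C@@]12CCC[C@@](C)(C(=O)OC(C)(C)C)[C@H]1[C@@H](C(=O)OC)C(C(=O)CS(=O)(=O)c1ccccc1)=C2
F9 | step 14 | 6-epi siloxane-bridged tricycle | C1=C[C@H]2[C@H]3[C@]4(CO[Si]2(C)C)CCC[C@@](C)(C(=O)OC(C)(C)C)[C@H]4[C@@H](C(=O)OC)[C@]3(C1)C(=O)CS(=O)(=O)c1ccccc1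
F10 | step 14 | 6-epi 11,20-diol | C1=C[C@H](O)[C@H]2[C@]3(CO)CCC[C@@](C)(C(=O)OC(C)(C)C)[C@H]3[C@@H](C(=O)OC)[C@]2(C1)C(=O)CS(=O)(=O)c1ccccc1
F11 | step 21 | C11 enone (11-oxo, C12=C13, 20-O-silyl ether) | C1=CC(=O)[C@H]2[C@]3(CO[Si](C)(C)C(C)(C)C)CCC[C@@](C)(C(=O)OC(C)(C)C)[C@H]3[C@H](C(=O)OC)[C@]2(C1)C(=O)CS(=O)(=O)c1ccccc1
F12 | step 21 | 11-oxo tetracycle with ring D closed and the 16-phenylsulfonyl group (C16 epimers) | O=C1C(S(=O)(=O)c2ccccc2)[C@@H]2CC(=O)[C@H]3[C@]4(CO[Si](C)(C)C(C)(C)C)CCC[C@@](C)(C(=O)OC(C)(C)C)[C@H]4[C@H](C(=O)OC)[C@]13C2
F13 | step 21 | 11,15-dione (ring D closed, C16 methylene group) | O=C1C[C@@H]2CC(=O)[C@H]3[C@]4(CO[Si](C)(C)C(C)(C)C)CCC[C@@](C)(C(=O)OC(C)(C)C)[C@H]4[C@H](C(=O)OC)[C@]13C2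
F14 | step 21 | C11 dithiolane of F13 | O=C1C[C@@H]2CC3(SCCS3)[C@H]4[C@]5(CO[Si](C)(C)C(C)(C)C)CCC[C@@](C)(C(=O)OC(C)(C)C)[C@H]5[C@H](C(=O)OC)[C@]14C2
F15 | step 28 | triacid enone (16-methylene-15-ketone, 7,19,20-trioic acid) | C=C1[C@@H]2CC[C@H]3[C@]4(C(=O)O)CCC[C@@](C)(C(=O)O)[C@H]4[C@H](C(=O)O)[C@]3(C2)C1=O
A1 | alternative 1 | tetracyclic 16-ketone with C1=C2, ester on C4 and silyloxymethyl groups on C4 and C10 | O=C1[C@@H]2CC[C@H]3[C@]4(CO[Si](C)(C)C(C)(C)C)C=CC[C@@](C(=O)OC)(CO[Si](C)(C)C(C)(C)C)[C@H]4[C@H](C(=O)OC)[C@]3(C2)[C@@H]1O[Si](C)(C)C(C)(C)C
A2 | alternative 2 | 19,20-lactone with vinyl and methyl on C4 and allyl on C10 | C=C[C@@]1(C)C(=O)OC[C@@]2(CC=C)[C@@H]1[C@H](C(=O)OC)[C@]34C[C@H](C5(OCCO5)C3)CC[C@H]42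
A3 | alternative 3 | tetracyclic 6-ketone with 16-methylene | C=C1[C@@H]2CC[C@H]3[C@]4(CO[Si](c5ccccc5)(c5ccccc5)C(C)(C)C)CCC[C@@](C)(C(=O)OC)[C@H]4C(=O)[C@]3(C2)C1
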